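The cyclohexane ring is divided into two three-carbon units, C2–C3–C4 and C5–C6–C1 (quinic acid numbering), so that the bonds C1–C2 and C4–C5 are made together. Two relationships in the ring carry this: the tertiary carbinol C1 (OH, CO2H) lies β to C3, an aldol retron of an α-keto ester, and C4–C5 becomes a Michael retron when the C5 oxygen is carried as boron. One amine-catalysed Michael/aldol cascade of a silyloxyacetone with a γ-boryl β,γ-unsaturated α-keto ester should therefore close the carbocycle and set C1, C4 and C5; the precursor is simply these two acyclic partners.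

Key step: step 3

Remark: locants C1–C6 are those of quinic acid (C1 carries CO2H, C3 the secondary caffeate, C4 and C5 the free hydroxyls); the sense of induction in step 3 is assigned by analogy with related enamine Michael additions, and the (R)-catalyst would be used if the opposite sense were found.

Step 1
Reactants: 1 4,4,5,5-tetramethyl-2-vinyl-1,3,2-dioxaborolane; 2 methyl 2-hydroxybut-3-enoate (racemic)
Product: 3 methyl (E)-2-hydroxy-4-(4,4,5,5-tetramethyl-1,3,2-dioxaborolan-2-yl)but-3-enoate (racemic)
Conditions: RuCl2(H2IMes)(=CH-C6H4-2-O-i-Pr) (second-generation Hoveyda–Grubbs catalyst, H2IMes = 1,3-dimesitylimidazolidin-2-ylidene, 3 mol %), 1 (2 equiv), CH2Cl2, 40 °C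
Reagents that add atoms: none
Why: Olefin cross-metathesis of a vinyl pinacol boronate with a terminal allylic alcohol should give the E-alkenyl boronate with loss of ethene; the carbinol centre is of no consequence because it is oxidised in step 2.

Step 2
Reactants: 3 methyl (E)-2-hydroxy-4-(4,4,5,5-tetramethyl-1,3,2-dioxaborolan-2-yl)but-3-enoate
Product: 4 methyl (E)-2-oxo-4-(4,4,5,5-tetramethyl-1,3,2-dioxaborolan-2-yl)but-3-enoate
Conditions: Dess–Martin periodinane (1.2 equiv), CH2Cl2, 0 °C to rt
Reagents that add atoms: none
Why: Dess–Martin oxidation of the allylic α-hydroxy ester should give the β,γ-unsaturated α-keto ester under neutral conditions that leave the C–B bond and the E-alkene untouched.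

Step 3
Reactants: 4 methyl (E)-2-oxo-4-(4,4,5,5-tetramethyl-1,3,2-dioxaborolan-2-yl)but-3-enoate; 5 1-[(tert-butyldimethylsilyl)oxy]propan-2-one
Product: 7 methyl (1R,4S,5R)-4-[(tert-butyldimethylsilyl)oxy]-1-hydroxy-3-oxo-5-(4,4,5,5-tetramethyl-1,3,2-dioxaborolan-2-yl)cyclohexane-1-carboxylate, via diketone 6 (not isolated)
Conditions: (S)-1-[3,5-bis(trifluoromethyl)phenyl]-3-(pyrrolidin-2-ylmethyl)thiourea (20 mol %), PhCO2H (20 mol %), 5 (3 equiv), toluene, 0 °C to rt
Reagents that add atoms: none
Why: The pyrrolidine forms the enamine of 5 at the silyloxy-bearing carbon, which adds to the boron-bearing β-carbon of 4 held by the thiourea (Michael addition, C4–C5), and a second enamine on the methyl side of diketone 6 then attacks the α-keto ester carbonyl (intramolecular aldol, C1–C2). The closest known reaction type is the amine-catalysed formal [3+3] Michael/aldol annulation of ketones with β,γ-unsaturated α-keto esters. The carbocycle closes in a 6-(enolendo)-exo-trig mode. C4 and C5 are set by the (S)-catalyst, whose E-enamine should meet the hydrogen-bonded E-enone in a synclinal arrangement on the face syn to the thiourea arm to give the syn (4S,5R) adduct, while C4, being epimerisable, can also settle into the all-equatorial chair; C1 follows from a chair transition state and a reversible aldol that place CO2Me equatorial and OH axial. The step needs the first enamine to form on the oxygenated side of 5, which the α-silyloxy group secures, and it needs C5 to keep its heteroatom, which is why boron stands in for the C5 oxygen: an alkoxy group there could be lost by β-elimination, a boryl group cannot.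

Step 4
Reactants: 7 methyl (1R,4S,5R)-4-[(tert-butyldimethylsilyl)oxy]-1-hydroxy-3-oxo-5-(4,4,5,5-tetramethyl-1,3,2-dioxaborolan-2-yl)cyclohexane-1-carboxylate
Product: 9 methyl 4-O-(tert-butyldimethylsilyl)quinate, via hydroxy boronate 8 (not isolated)
Conditions: LiBH(s-Bu)3 (2.5 equiv), THF, −78 °C; then NaBO3·4H2O, H2O, 0 °C to rt
Reagents that add atoms: sodium perborate (hydrate water omitted), O[B-]1(O)OO[B-](O)(O)OO1.[Na+].[Na+]
Why: Approach-controlled ketone reduction followed by boronate oxidation: the bulky hydride should attack C3 equatorially, away from the axial C1 alkoxide, to give the axial 3-OH cis to O1 and O4, and perborate should convert C5–B into C5–OH with retention.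

Step 5
Reactants: 9 methyl 4-O-(tert-butyldimethylsilyl)quinate
Product: 10 4-O-(tert-butyldimethylsilyl)quinide (1,5-lactone; 1-OH and 3-OH free)
Conditions: PPTS (0.2 equiv), 4 Å molecular sieves, toluene, 100 °C
Reagents that add atoms: none
Why: Acid-catalysed intramolecular transesterification (lactonisation): only the 5-OH is cis to the ester, so the γ-lactone should form and mask O5 and the carboxyl group together, driven by removal of methanol on the sieves.

Step 6
Reactants: 11 caffeic acid
Product: 12 (E)-3-(3,4-diacetoxyphenyl)prop-2-enoic acid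
Conditions: Ac2O, pyridine, DMAP (cat.), rt; aqueous work-up
Reagents that add atoms: acetic anhydride, CC(=O)OC(C)=O
Why: Acetylation of both phenols by nucleophilic acyl transfer protects the catechol, and any mixed anhydride at the acid is hydrolysed on work-up.

Step 7
Reactants: 12 (E)-3-(3,4-diacetoxyphenyl)prop-2-enoic acid
Product: 13 (E)-3-(3,4-diacetoxyphenyl)prop-2-enoyl chloride
Conditions: (COCl)2, DMF (cat.), CH2Cl2, 0 °C to rt
Reagents that add atoms: oxalyl chloride, ClC(=O)C(Cl)=O
Why: Acid chloride formation through the chloroiminium species from oxalyl chloride and DMF, to which the aryl acetates and the E-alkene are inert.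

Step 8
Reactants: 10 4-O-(tert-butyldimethylsilyl)quinide; 13 (E)-3-(3,4-diacetoxyphenyl)prop-2-enoyl chloride
Product: 14 1,3-bis-O-[(E)-3-(3,4-diacetoxyphenyl)prop-2-enoyl]-4-O-(tert-butyldimethylsilyl)quinide
Conditions: 13 (3 equiv), DMAP (0.5 equiv), pyridine, CH2Cl2, rt to 40 °C
Reagents that add atoms: none
Why: DMAP-catalysed acylation of the only two free hydroxyl groups, the tertiary 1-OH and the equatorial 3-OH of the lactone, touches no stereocentre.

Step 9
Reactants: 14 1,3-bis-O-[(E)-3-(3,4-diacetoxyphenyl)prop-2-enoyl]-4-O-(tert-butyldimethylsilyl)quinide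
Product: 15 1,3-di-O-caffeoylquinic acid
Conditions: 2 M aq. HCl/THF (1:3), rt, several days
Reagents that add atoms: water, O
Why: Acid hydrolysis should open the bridged γ-lactone and cleave the silyl ether and the four aryl acetates, while the two hindered cinnamate esters survive and base-promoted acyl migration is avoided.

Compound list
1 | 4,4,5,5-tetramethyl-2-vinyl-1,3,2-dioxaborolane (vinylboronic acid pinacol ester) | C=CB1OC(C)(C)C(C)(C)O1 | starting material
2 | methyl 2-hydroxybut-3-enoate (racemic) | C=CC(O)C(=O)OC | starting material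
3 | methyl (E)-2-hydroxy-4-(4,4,5,5-tetramethyl-1,3,2-dioxaborolan-2-yl)but-3-enoate (racemic) | COC(=O)C(O)/C=C/B1OC(C)(C)C(C)(C)O1 | intermediate
4 | methyl (E)-2-oxo-4-(4,4,5,5-tetramethyl-1,3,2-dioxaborolan-2-yl)but-3-enoate | COC(=O)C(=O)/C=C/B1OC(C)(C)C(C)(C)O1 | intermediate
5 | 1-[(tert-butyldimethylsilyl)oxy]propan-2-one | CC(=O)CO[Si](C)(C)C(C)(C)C | starting material
6 | methyl (4R,5S)-5-[(tert-butyldimethylsilyl)oxy]-2,6-dioxo-4-(4,4,5,5-tetramethyl-1,3,2-dioxaborolan-2-yl)heptanoate | CC(=O)[C@@H](O[Si](C)(C)C(C)(C)C)[C@H](B1OC(C)(C)C(C)(C)O1)CC(=O)C(=O)OC | intermediate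
7 | methyl (1R,4S,5R)-4-[(tert-butyldimethylsilyl)oxy]-1-hydroxy-3-oxo-5-(4,4,5,5-tetramethyl-1,3,2-dioxaborolan-2-yl)cyclohexane-1-carboxylate | O=C1C[C@@](O)(C(=O)OC)C[C@@H](B2OC(C)(C)C(C)(C)O2)[C@@H]1O[Si](C)(C)C(C)(C)C | intermediate
8 | methyl (1R,3R,4S,5R)-4-[(tert-butyldimethylsilyl)oxy]-1,3-dihydroxy-5-(4,4,5,5-tetramethyl-1,3,2-dioxaborolan-2-yl)cyclohexane-1-carboxylate | O[C@@H]1C[C@@](O)(C(=O)OC)C[C@@H](B2OC(C)(C)C(C)(C)O2)[C@@H]1O[Si](C)(C)C(C)(C)C | intermediate
9 | methyl 4-O-(tert-butyldimethylsilyl)quinate (1-OH, 3-OH and 4-silyloxy on one face, 5-OH and CO2Me on the other, as in (−)-quinic acid) | O[C@@H]1C[C@@](O)(C(=O)OC)C[C@@H](O)[C@@H]1O[Si](C)(C)C(C)(C)C | intermediate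
10 | 4-O-(tert-butyldimethylsilyl)quinide (1,5-lactone of the acid of 9) | O[C@@H]1C[C@@](O)(C(=O)O2)C[C@@H]2[C@@H]1O[Si](C)(C)C(C)(C)C | intermediate
11 | caffeic acid | OC(=O)/C=C/c1ccc(O)c(O)c1 | starting material
12 | (E)-3-(3,4-diacetoxyphenyl)prop-2-enoic acid | OC(=O)/C=C/c1ccc(OC(C)=O)c(OC(C)=O)c1 | intermediate
13 | (E)-3-(3,4-diacetoxyphenyl)prop-2-enoyl chloride | ClC(=O)/C=C/c1ccc(OC(C)=O)c(OC(C)=O)c1 | intermediate
14 | 1,3-bis-O-[(E)-3-(3,4-diacetoxyphenyl)prop-2-enoyl]-4-O-(tert-butyldimethylsilyl)quinide | CC(=O)Oc1ccc(/C=C/C(=O)O[C@@H]2C[C@@](OC(=O)/C=C/c3ccc(OC(C)=O)c(OC(C)=O)c3)(C(=O)O4)C[C@@H]4[C@@H]2O[Si](C)(C)C(C)(C)C)cc1OC(C)=O | intermediate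
15 | 1,3-di-O-caffeoylquinic acid | O=C(/C=C/c1ccc(O)c(O)c1)O[C@@H]1C[C@@](OC(=O)/C=C/c2ccc(O)c(O)c2)(C(=O)O)C[C@@H](O)[C@@H]1O | target

Total step count: 9. Longest linear sequence: 7 steps (steps 1, 2, 3, 4, 5, 8, 9); steps 6 and 7 form the side branch to 13.

Steps most likely to fail

Step 3. The cascade may stop after the conjugate addition, with the diketone resting as a cyclic hemiketal. The first enamine may also form on the methyl side of 5, or face selectivity at the boron-bearing carbon may be poor.

Step 4. Facial control at C3 may be lost, or the silyl group may migrate and the methyl ester may be saponified during the basic oxidative work-up. The fallback sets out from 7 and changes the control element from steric approach to chelation. A Narasaka–Prasad reduction (Et2BOMe, NaBH4, THF/MeOH, −78 °C) uses the boron chelate between the 1-OH and the C3 carbonyl to deliver the syn-1,3-diol 8, which is isolated. The C–B bond is then oxidised in a separate step at neutral pH (H2O2, pH 7 phosphate buffer), returning at 9; no new compound arises (entry F0).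

Step 5. The silyl ether may be lost under the acid, or the ester–lactone equilibrium may not be driven to the lactone. The fallback sets out from 9 and closes the lactone by carboxyl activation instead of transesterification. Me3SnOH in 1,2-dichloroethane at 70 °C should cleave the methyl ester to the carboxylic acid F1. A Yamaguchi lactonisation (2,4,6-trichlorobenzoyl chloride, Et3N, then DMAP, dilute toluene) would return at 10, since only the 5-OH can reach the activated carboxyl group.

Further compounds
F0 | step 4 | none | none
F1 | step 5 | 4-O-(tert-butyldimethylsilyl)quinic acid | O[C@@H]1C[C@@](O)(C(=O)O)C[C@@H](O)[C@@H]1O[Si](C)(C)C(C)(C)C
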